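**Plan**
- Retrosynthetic cuts, in order: (i) the two phenols are masked as benzyl ethers and the diarylmethane CH2 is raised to a ketone; (ii) the ArCH2–CH2Ar bond of the ethylene bridge is cut, giving a 2-methylbenzophenone and a 3-oxygenated benzyl bromide; (iii) the bond between the dimethoxy ring and the carbonyl carbon is cut, giving an aryl bromide and a Weinreb amide.
- Enabling feature: on the dimethoxy ring, the carbon bearing the 4-hydroxybenzyl group is ortho to the carbon bearing the bridge. With the 4-hydroxybenzyl CH2 held as a ketone, the bridge carbon (still a methyl group) is the vinylogous α-position of a non-enolisable diaryl ketone through the ring C=C bond, so it alone can be metalated and benzylated.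
- Forward order: the ketone synthesis fixes the 1,2,3,5-pattern of the dimethoxy ring through the position of the bromine; lateral lithiation–alkylation then joins the two halves; the helper carbonyl and both benzyl ethers are removed in the last two steps. All three benzene rings are bought, none is built.
- Stereochemistry: the target has no stereocentre and no stereogenic double bond. The carbinol carbon of the penultimate compound is racemic and is erased in the final hydrogenolysis.

Key step: step 3

Remark: 1-bromo-2,4-dimethoxy-6-methylbenzene (2-bromo-3,5-dimethoxytoluene), 4-(benzyloxy)benzoyl chloride and 1-(benzyloxy)-3-(bromomethyl)benzene are taken to be catalogue compounds.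

**Step 1**
Reactants: 1 4-(benzyloxy)benzoyl chloride
Product: 2 4-(benzyloxy)-N-methoxy-N-methylbenzamide
Conditions: MeNH(OMe)·HCl, Et3N, CH2Cl2, 0 °C → rt
Reagents that add atoms: N,O-dimethylhydroxylamine hydrochloride, CNOC.Cl
Why: N-acylation of the hydroxylamine by the acid chloride (Weinreb amide formation) should be clean, with Et3N taking up both equivalents of HCl and the aryl benzyl ether inert.

**Step 2**
Reactants: 3 1-bromo-2,4-dimethoxy-6-methylbenzene; 2 4-(benzyloxy)-N-methoxy-N-methylbenzamide
Product: 6 [4-(benzyloxy)phenyl](2,4-dimethoxy-6-methylphenyl)methanone, via aryllithium 4 (not isolated), via tetrahedral lithium adduct 5 (not isolated)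
Conditions: n-BuLi, THF, −78 °C; then 2, −78 → 0 °C; 1 M HCl
Reagents that add atoms: none
Why: Bromine–lithium exchange at −78 °C should outrun any deprotonation and place the metal on the ring carbon between the methyl and a methoxy group, and the aryllithium should add only once because the chelated adduct 5 survives until the acidic quench (Weinreb ketone synthesis).

**Step 3**
Reactants: 6 [4-(benzyloxy)phenyl](2,4-dimethoxy-6-methylphenyl)methanone; 7 1-(benzyloxy)-3-(bromomethyl)benzene
Product: 9 [4-(benzyloxy)phenyl]{2-[2-(3-(benzyloxy)phenyl)ethyl]-4,6-dimethoxyphenyl}methanone, via lithium dienolate 8 (not isolated)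
Conditions: LiTMP (from TMPH, n-BuLi), THF, −78 °C; then 7, −78 → −20 °C; aq. NH4Cl
Reagents that add atoms: none
Why: LiTMP should remove a proton from the ring methyl group, the only C–H conjugated through the ring C=C bond to the carbonyl of the non-enolisable diaryl ketone, to give the o-quinodimethane lithium dienolate 8, whose exocyclic methylene carbon attacks benzylic bromide 7 in an SN2 step that restores aromaticity and forms the CH2–CH2 bridge. The closest known reaction type is the lateral lithiation–benzylation of ortho-toluoyl carbonyl compounds (for example 2,4-dimethoxy-6-methylbenzoate esters with lithium amides), applied here to the ketone that already carries the third ring. No ring is closed and no stereocentre is formed. Site selectivity of deprotonation is secured by the substrate, since the ketone has no α-hydrogen, the ring and OCH2Ph hydrogens are far weaker acids towards an amide base, and lithium can sit between the enolate oxygen and the flanking methoxy group; LiTMP is chosen because it has no C–H next to nitrogen, so it cannot transfer hydride to the ketone, and it is too hindered to add. Carbon- rather than oxygen-alkylation should follow from rearomatisation and the soft benzylic electrophile, and single alkylation from the lower acidity and greater hindrance of the secondary benzylic position of 9 when no excess base is used.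

**Step 4**
Reactants: 9 [4-(benzyloxy)phenyl]{2-[2-(3-(benzyloxy)phenyl)ethyl]-4,6-dimethoxyphenyl}methanone
Product: 10 rac-[4-(benzyloxy)phenyl]{2-[2-(3-(benzyloxy)phenyl)ethyl]-4,6-dimethoxyphenyl}methanol
Conditions: LiAlH4, THF, 0 °C → reflux; aq. NaOH work-up
Reagents that add atoms: none
Why: Hydride addition of LiAlH4 to the hindered diaryl ketone should give the carbinol as a racemate (no control is needed, since step 5 turns this carbon into CH2), with benzyl and methyl ethers inert.

**Step 5**
Reactants: 10 rac-[4-(benzyloxy)phenyl]{2-[2-(3-(benzyloxy)phenyl)ethyl]-4,6-dimethoxyphenyl}methanol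
Product: 11 Gymconopin D, 3-{2-[2-(4-hydroxybenzyl)-3,5-dimethoxyphenyl]ethyl}phenol
Conditions: H2 (1 atm), 10% Pd/C, EtOH–EtOAc, rt
Reagents that add atoms: none
Why: Catalytic hydrogenolysis should cleave both O-benzyl ethers and the doubly benzylic C–OH bond, which is activated by the ortho and para methoxy groups and, after debenzylation, by the para hydroxyl, while aryl methyl ethers, phenols and the saturated bridge are inert and no stereocentre remains.

**Compound list**
1 | 4-(benzyloxy)benzoyl chloride | O=C(Cl)c1ccc(OCc2ccccc2)cc1 | starting material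
2 | 4-(benzyloxy)-N-methoxy-N-methylbenzamide | CON(C)C(=O)c1ccc(OCc2ccccc2)cc1 | intermediate
3 | 1-bromo-2,4-dimethoxy-6-methylbenzene | COc1cc(C)c(Br)c(OC)c1 | starting material
4 | (2,4-dimethoxy-6-methylphenyl)lithium | [Li]c1c(C)cc(OC)cc1OC | intermediate (not isolated)
5 | lithium [4-(benzyloxy)phenyl](2,4-dimethoxy-6-methylphenyl)[methoxy(methyl)amino]methanolate | [Li]OC(N(C)OC)(c1ccc(OCc2ccccc2)cc1)c1c(C)cc(OC)cc1OC | intermediate (not isolated)
6 | [4-(benzyloxy)phenyl](2,4-dimethoxy-6-methylphenyl)methanone | COc1cc(C)c(C(=O)c2ccc(OCc3ccccc3)cc2)c(OC)c1 | intermediate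
7 | 1-(benzyloxy)-3-(bromomethyl)benzene | BrCc1cccc(OCc2ccccc2)c1 | starting material
8 | lithium [4-(benzyloxy)phenyl](2,4-dimethoxy-6-methylidenecyclohexa-2,4-dien-1-ylidene)methanolate (enolate geometry not defined) | [Li]OC(c1ccc(OCc2ccccc2)cc1)=C1C(=C)C=C(OC)C=C1OC | intermediate (not isolated)
9 | [4-(benzyloxy)phenyl]{2-[2-(3-(benzyloxy)phenyl)ethyl]-4,6-dimethoxyphenyl}methanone | COc1cc(CCc2cccc(OCc3ccccc3)c2)c(C(=O)c2ccc(OCc3ccccc3)cc2)c(OC)c1 | intermediate
10 | rac-[4-(benzyloxy)phenyl]{2-[2-(3-(benzyloxy)phenyl)ethyl]-4,6-dimethoxyphenyl}methanol (racemic carbinol) | COc1cc(CCc2cccc(OCc3ccccc3)c2)c(C(O)c2ccc(OCc3ccccc3)cc2)c(OC)c1 | intermediate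
11 | Gymconopin D (achiral) | COc1cc(CCc2cccc(O)c2)c(Cc2ccc(O)cc2)c(OC)c1 | target

**Totals**
Total step count: 5. Longest linear sequence: 5 steps (1 → 2 → 6 → 9 → 10 → 11); the branch from 3 is 4 steps.

**Steps most likely to fail**

Step 3. The di-ortho-substituted aryl ketone may not reach the planar dienolate geometry, so deprotonation could be slow or incomplete. Electron transfer from the dienolate to the benzylic bromide could lead to homocoupling of the electrophile, and a second alkylation at the new benzylic position is possible. The fallback moves the lateral metalation to an ester, where it is documented on exactly this ring, and builds the diarylmethane afterwards. It sets out from 3 and returns at 10. Bromine–lithium exchange on 3 (n-BuLi, THF, −78 °C) and addition of the resulting 4 to excess ethyl chloroformate should give ethyl 2,4-dimethoxy-6-methylbenzoate F1. LDA (THF, −78 °C) should convert it into the lithium dienolate of ethyl 2,4-dimethoxy-6-methylbenzoate F2, which 7 should alkylate to ethyl 2-{2-[3-(benzyloxy)phenyl]ethyl}-4,6-dimethoxybenzoate F3. LiAlH4 (THF) should reduce the ester to (2-{2-[3-(benzyloxy)phenyl]ethyl}-4,6-dimethoxyphenyl)methanol F4, and MnO2 (CH2Cl2) should oxidise it to 2-{2-[3-(benzyloxy)phenyl]ethyl}-4,6-dimethoxybenzaldehyde F5. Addition of [4-(benzyloxy)phenyl]magnesium bromide F6 (from purchased 1-(benzyloxy)-4-bromobenzene and Mg, THF) should then give carbinol 10, which enters step 5.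

Step 5. Hydrogenolysis of the hindered carbinol C–O bond may stall after debenzylation. Alternatively, traces of acid on the catalyst may ionise the doubly activated benzhydrol, whose cation can close a seven-membered ring onto the oxygenated bridge ring by Friedel–Crafts attack or can oligomerise. The fallback replaces catalytic hydrogenolysis by ionic deoxygenation and a Lewis-acid debenzylation. It sets out from 10 and returns at 11. Et3SiH (large excess) with CF3CO2H in CH2Cl2 at −40 → 0 °C should trap the cation by hydride transfer as soon as it forms and give 1-{2-[3-(benzyloxy)phenyl]ethyl}-2-{[4-(benzyloxy)phenyl]methyl}-3,5-dimethoxybenzene F7. BCl3 with pentamethylbenzene in CH2Cl2 at −78 °C should then remove both benzyl groups while sparing the aryl methyl ethers, giving 11.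

Step 2. The hindered, strongly basic aryllithium may attack the N-methoxy group of the amide (base-induced N–O cleavage) or add so slowly that it is merely protonated on work-up. The fallback goes through the alcohol oxidation level. It sets out from 3 and returns at 6. Aryllithium 4, generated as before, should add to purchased 4-(benzyloxy)benzaldehyde to give rac-[4-(benzyloxy)phenyl](2,4-dimethoxy-6-methylphenyl)methanol F8, and MnO2 (CH2Cl2) or Dess–Martin periodinane should oxidise this carbinol to ketone 6.

**Further compounds**
F1 | step 3 | ethyl 2,4-dimethoxy-6-methylbenzoate | CCOC(=O)c1c(C)cc(OC)cc1OC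
F2 | step 3 | lithium dienolate of ethyl 2,4-dimethoxy-6-methylbenzoate (lithium ethoxy(2,4-dimethoxy-6-methylidenecyclohexa-2,4-dien-1-ylidene)methanolate) | [Li]OC(OCC)=C1C(=C)C=C(OC)C=C1OC
F3 | step 3 | ethyl 2-{2-[3-(benzyloxy)phenyl]ethyl}-4,6-dimethoxybenzoate | CCOC(=O)c1c(CCc2cccc(OCc3ccccc3)c2)cc(OC)cc1OC
F4 | step 3 | (2-{2-[3-(benzyloxy)phenyl]ethyl}-4,6-dimethoxyphenyl)methanol | OCc1c(CCc2cccc(OCc3ccccc3)c2)cc(OC)cc1OC
F5 | step 3 | 2-{2-[3-(benzyloxy)phenyl]ethyl}-4,6-dimethoxybenzaldehyde | O=Cc1c(CCc2cccc(OCc3ccccc3)c2)cc(OC)cc1OC
F6 | step 3 | [4-(benzyloxy)phenyl]magnesium bromide | Br[Mg]c1ccc(OCc2ccccc2)cc1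
F7 | step 5 | 1-{2-[3-(benzyloxy)phenyl]ethyl}-2-{[4-(benzyloxy)phenyl]methyl}-3,5-dimethoxybenzene | COc1cc(CCc2cccc(OCc3ccccc3)c2)c(Cc2ccc(OCc3ccccc3)cc2)c(OC)c1
F8 | step 2 | rac-[4-(benzyloxy)phenyl](2,4-dimethoxy-6-methylphenyl)methanol | COc1cc(C)c(C(O)c2ccc(OCc3ccccc3)cc2)c(OC)c1
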